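## Retrosynthetic overview

1. Target ⇒ cut the cyclohexa-2,5-dienone at C1–C2 and C3–C4: a two-carbon ring expansion of a 3,4-dimethoxy-4-alkylcyclobutenone with pent-1-en-4-yne (C–C activation by zerovalent nickel). The alkyne supplies C2, C3 and the allyl group.
2. Cyclobutenone ⇒ C4–C8 bond: a configurationally defined secondary alkyllithium adds to methyl semisquarate and the alkoxide is trapped as its methyl ether.
3. Alkyllithium ⇒ (R)-iodide ⇒ (S)-carbinol ⇒ aryl Grignard reagent + (S)-propylene oxide; the arene comes from catechol.
4. Methyl semisquarate ⇒ dimethyl squarate ⇒ squaric acid.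
5. Ring order: the aromatic ring and the four-membered ring are bought; the six-membered dienone ring is formed last, by the ring expansion.

Assumption: catechol, (S)-propylene oxide, squaric acid and pent-1-en-4-yne are purchased; everything else is made.

## Route

Step 1
Reactants: 1 catechol (benzene-1,2-diol)
Product: 2 1,2-dimethoxybenzene (veratrole)
Conditions: MeI (2.5 equiv), K2CO3, acetone, reflux
Reagents that add atoms: iodomethane, CI
Why: Williamson ether synthesis (SN2 O-methylation of both phenoxides); no stereocentre is involved.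

Step 2
Reactants: 2 1,2-dimethoxybenzene
Product: 3 4-bromo-1,2-dimethoxybenzene
Conditions: NBS (1.05 equiv), MeCN, 0 °C → rt
Reagents that add atoms: N-bromosuccinimide, O=C1CCC(=O)N1Br
Why: Electrophilic aromatic bromination para to a methoxy group; positions 4 and 5 are equivalent and position 3 is hindered, so one monobromide forms.

Step 3
Reactants: 3 4-bromo-1,2-dimethoxybenzene; 4 (S)-propylene oxide [(2S)-2-methyloxirane]
Product: 6 (2S)-1-(3,4-dimethoxyphenyl)propan-2-ol, via aryl Grignard reagent 5 (not isolated)
Conditions: Mg, THF, reflux; then CuI (10 mol %), 4 (1.2 equiv), −30 → 0 °C; aq. NH4Cl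
Reagents that add atoms: none
Why: Grignard formation, then copper-catalysed SN2 opening of the epoxide at its CH2 terminus; the stereocentre of 4 is not touched, so 6 is (S).

Step 4
Reactants: 6 (2S)-1-(3,4-dimethoxyphenyl)propan-2-ol
Product: 7 4-[(2R)-2-iodopropyl]-1,2-dimethoxybenzene
Conditions: PPh3, I2, imidazole, CH2Cl2, −10 → 0 °C, dark, short reaction time
Reagents that add atoms: iodine, II
Why: Appel reaction; iodide displaces the alkoxyphosphonium group by SN2 with inversion, (S) → (R), and low temperature limits racemisation by iodide exchange.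

Step 5
Reactants: 8 squaric acid (3,4-dihydroxycyclobut-3-ene-1,2-dione)
Product: 9 dimethyl squarate (3,4-dimethoxycyclobut-3-ene-1,2-dione)
Conditions: HC(OMe)3, MeOH, reflux
Reagents that add atoms: trimethyl orthoformate, COC(OC)OC; methanol, CO
Why: Self-catalysed vinylogous Fischer esterification, driven by the orthoester as water scavenger.

Step 6
Reactants: 9 dimethyl squarate
Product: 11 3-methoxycyclobut-3-ene-1,2-dione (methyl semisquarate), via hydride adduct 10 (not isolated)
Conditions: LiAlH(OtBu)3 (1.05 equiv), THF, −78 °C; aq. HCl; then conc. HCl (cat.), CH2Cl2, rt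
Reagents that add atoms: water, O
Why: Selective 1,2-reduction of one carbonyl by the bulky hydride, then acid-induced ionisation of the allylic carbinol, capture by water at the methoxy-bearing carbon and loss of methanol (an allylic transposition documented for diisopropyl squarate); 10 is racemic and its stereocentre disappears.

Step 7
Reactants: 7 4-[(2R)-2-iodopropyl]-1,2-dimethoxybenzene; 11 3-methoxycyclobut-3-ene-1,2-dione
Product: 14 (4R)-3,4-dimethoxy-4-[(2R)-1-(3,4-dimethoxyphenyl)propan-2-yl]cyclobut-2-en-1-one, via secondary alkyllithium 12 (not isolated), via lithium alkoxide 13 (not isolated)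
Conditions: 7 (1.3 equiv) added to tBuLi (2.6 equiv), pentane/Et2O 3:2, −100 °C, 1 min; 11 (1.0 equiv) in Et2O, −100 → −78 °C; MeOTf (3 equiv), THF, −78 → 0 °C; chromatography
Reagents that add atoms: methyl trifluoromethanesulfonate, COS(=O)(=O)C(F)(F)F
Why: Iodine–lithium exchange at −100 °C in pentane/ether gives the unstabilised secondary alkyllithium 12 with retention, and its 1,2-addition (retention at the carbanion carbon, so C8 stays R) goes to the ketone-type carbonyl of 11 next to the methoxy-bearing carbon, not to the vinylogous ester carbonyl; the new C4 centre forms on a planar, unbiased carbonyl (expected dr near 1:1), so after Williamson-type trapping of 13 with MeOTf the (4R) epimer 14 is isolated by chromatography and its configuration confirmed by X-ray or by correlation with 16.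

Step 8
Reactants: 14 (4R)-3,4-dimethoxy-4-[(2R)-1-(3,4-dimethoxyphenyl)propan-2-yl]cyclobut-2-en-1-one; 15 pent-1-en-4-yne
Product: 16 (4S)-4,5-dimethoxy-4-[(2R)-1-(3,4-dimethoxyphenyl)propan-2-yl]-2-(prop-2-en-1-yl)cyclohexa-2,5-dien-1-one
Conditions: Ni(cod)2 (10 mol %), PPh3 (20 mol %), 15 (3 equiv, syringe pump), toluene, 0 °C → rt
Reagents that add atoms: none
Why: Proposed new method: zerovalent nickel inserts into the strained C1(acyl)–C4 σ-bond of 14 to give a divalent nickelacyclopentenone (or its face-bound η4-vinylketene form), the terminal alkyne inserts so that its unsubstituted carbon bonds to the fully substituted C4 (steric control), and acyl–alkenyl reductive elimination closes the six-membered ring; because C4 carries no hydrogen the product cannot tautomerise to a phenol and is released as the cross-conjugated dienone, and because C4 stays bound to one face of nickel its configuration is retained (4R in 14 becomes 4S in 16 only through a change of CIP priorities); closest known reaction type: nickel-catalysed cyclobutenone–alkyne benzannulation to phenols and nickel-catalysed alkyne insertion into cyclobutanones and azetidin-3-ones (formal [4+2] C–C activation), not yet shown for a 4-alkoxy-4-alkylcyclobutenone, for a dienone product or with transfer of a quaternary stereocentre.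

## Compound list

1 | catechol (benzene-1,2-diol) | Oc1ccccc1O | starting material
2 | 1,2-dimethoxybenzene | COc1ccccc1OC | intermediate
3 | 4-bromo-1,2-dimethoxybenzene | COc1ccc(Br)cc1OC | intermediate
4 | (S)-propylene oxide, (2S)-2-methyloxirane | C[C@H]1CO1 | starting material
5 | (3,4-dimethoxyphenyl)magnesium bromide | COc1ccc([Mg]Br)cc1OC | intermediate
6 | (2S)-1-(3,4-dimethoxyphenyl)propan-2-ol | C[C@H](O)Cc1ccc(OC)c(OC)c1 | intermediate
7 | 4-[(2R)-2-iodopropyl]-1,2-dimethoxybenzene | C[C@@H](I)Cc1ccc(OC)c(OC)c1 | intermediate
8 | squaric acid (3,4-dihydroxycyclobut-3-ene-1,2-dione) | OC1=C(O)C(=O)C1=O | starting material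
9 | dimethyl squarate (3,4-dimethoxycyclobut-3-ene-1,2-dione) | COC1=C(OC)C(=O)C1=O | intermediate
10 | 4-hydroxy-2,3-dimethoxycyclobut-2-en-1-one (racemic) | COC1=C(OC)C(O)C1=O | intermediate
11 | 3-methoxycyclobut-3-ene-1,2-dione (methyl semisquarate) | COC1=CC(=O)C1=O | intermediate
12 | [(2R)-1-(3,4-dimethoxyphenyl)propan-2-yl]lithium | C[C@@H]([Li])Cc1ccc(OC)c(OC)c1 | intermediate
13 | lithium (1R)-1-[(2R)-1-(3,4-dimethoxyphenyl)propan-2-yl]-2-methoxy-4-oxocyclobut-2-en-1-olate | O=C1C=C(OC)[C@]1(O[Li])[C@H](C)Cc1ccc(OC)c(OC)c1 | intermediate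
14 | (4R)-3,4-dimethoxy-4-[(2R)-1-(3,4-dimethoxyphenyl)propan-2-yl]cyclobut-2-en-1-one | O=C1C=C(OC)[C@]1(OC)[C@H](C)Cc1ccc(OC)c(OC)c1 | intermediate
15 | pent-1-en-4-yne | C=CCC#C | starting material
16 | (4S)-4,5-dimethoxy-4-[(2R)-1-(3,4-dimethoxyphenyl)propan-2-yl]-2-(prop-2-en-1-yl)cyclohexa-2,5-dien-1-one | C=CCC1=C[C@@](OC)([C@H](C)Cc2ccc(OC)c(OC)c2)C(OC)=CC1=O | target

## Step count and risks

Total steps: 8. Longest linear sequence: 6 (steps 1, 2, 3, 4, 7, 8); steps 5 and 6 form the second branch.

Three steps most likely to fail:

**Step 8 (the proposed new ring expansion).** Possible failures are alkyne oligomerisation at zerovalent nickel, the wrong insertion regiochemistry, β-hydride loss from C8–H in the nickelacycle, or loss of C4 configuration through a free vinylketene. The fallback uses known chemistry, sets out from 12 (generated from 7 exactly as in step 7) and comes back to the route at 16. Purchased 1,4-benzoquinone F1 is allylated with allyltributylstannane and BF3·OEt2 (CH2Cl2, −78 °C) to 2-allylbenzene-1,4-diol F2. Ag2O (Et2O, rt) oxidises this to 2-allyl-1,4-benzoquinone F3. MeOH/ZnCl2 (rt; a second equivalent of F3 acts as oxidant and returns F2) gives 2-allyl-5-methoxy-1,4-benzoquinone F4. Alkyllithium 12 adds at −100 → −78 °C to the carbonyl of F4 next to the methoxy-bearing carbon (the other carbonyl is a hindered vinylogous ester) to give lithium dienone alkoxide F5, which MeOTf methylates to 16. The C4 epimer is removed by HPLC.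

**Step 7 (alkyllithium addition and trapping).** Possible failures are partial loss of configuration of 12 (checked by chiral HPLC of 14), the uncontrolled C4 centre, and incomplete methylation of the hindered alkoxide in the cold ether mixture. The fallback sets out from 13 and comes back at 14. The reaction is quenched with aq. NH4Cl to give (4R)-4-hydroxy-3-methoxy-4-[(2R)-1-(3,4-dimethoxyphenyl)propan-2-yl]cyclobut-2-en-1-one F6 together with its C4 epimer. The two carbinols are separated by chromatography or crystallisation, and F6 is methylated under neutral Purdie conditions (MeI, Ag2O, MeCN, rt) to 14.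

**Step 6 (methyl semisquarate).** The methyl ester is more prone to hydrolysis and over-reduction than the isopropyl ester for which the sequence is established. The fallback sets out from 8 and comes back at 11. Squaric acid and propan-2-ol (benzene, Dean–Stark) give diisopropyl squarate F7. LiAlH(OtBu)3 (THF, −78 °C), then conc. HCl (CH2Cl2), give, through 4-hydroxy-2,3-diisopropoxycyclobut-2-en-1-one F8, the robust 3-isopropoxycyclobut-3-ene-1,2-dione F9. Acid-catalysed alkoxy exchange (MeOH, cat. TsOH, 40 °C) then gives 11.

## Further compounds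

F1 | step 8 | 1,4-benzoquinone (purchased) | O=C1C=CC(=O)C=C1
F2 | step 8 | 2-allylbenzene-1,4-diol | C=CCc1cc(O)ccc1O
F3 | step 8 | 2-allyl-1,4-benzoquinone | C=CCC1=CC(=O)C=CC1=O
F4 | step 8 | 2-allyl-5-methoxy-1,4-benzoquinone | C=CCC1=CC(=O)C(OC)=CC1=O
F5 | step 8 | lithium (1S)-1-[(2R)-1-(3,4-dimethoxyphenyl)propan-2-yl]-2-methoxy-4-oxo-5-(prop-2-en-1-yl)cyclohexa-2,5-dien-1-olate | C=CCC1=C[C@@](O[Li])([C@H](C)Cc2ccc(OC)c(OC)c2)C(OC)=CC1=O
F6 | step 7 | (4R)-4-hydroxy-3-methoxy-4-[(2R)-1-(3,4-dimethoxyphenyl)propan-2-yl]cyclobut-2-en-1-one | O=C1C=C(OC)[C@]1(O)[C@H](C)Cc1ccc(OC)c(OC)c1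
F7 | step 6 | diisopropyl squarate, 3,4-di(propan-2-yloxy)cyclobut-3-ene-1,2-dione | CC(C)OC1=C(OC(C)C)C(=O)C1=O
F8 | step 6 | 4-hydroxy-2,3-di(propan-2-yloxy)cyclobut-2-en-1-one (racemic) | CC(C)OC1=C(OC(C)C)C(O)C1=O
F9 | step 6 | 3-(propan-2-yloxy)cyclobut-3-ene-1,2-dione | CC(C)OC1=CC(=O)C1=O
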